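Start from the larch run.

| flask | Q | J | remark | time |
|---|---|---|---|---|
| larch | 0.43 M | 1.1 equiv | run made earlier |  |
| oak | 0.21 M | 1.1 equiv | run made earlier |  |
| elm | 0.86 M | 1.1 equiv | run made earlier |  |
| amber | 0.43 M | 1.10 equiv (fed, over 24.0 h) | a stirred flask in which J is dosed at a steady rate over 24.0 h without added volume, worked up at 30 h | 30 h |
| red | 0.43 M | 1.10 equiv | a single well-mixed tank run continuously and read at steady state, 30 h in it on average |  |
| violet | 0.43 M | 1.10 equiv | everything together in a closed stirred flask, run for 30 h | 30 h |
| teal | 0.43 M (fed, over 24.0 h) | 1.10 equiv | a stirred flask in which Q is dosed at a steady rate over 24.0 h without added volume, worked up at 30 h | 30 h |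

- larch (time / h: L / %, G / %, Q / %): 6.00: 65.8, 10.8, 13.4; 12.0: 69.2, 13.2, 8.2; 20.0: 70.6, 14.3, 7.4; 25.0: 70.6, 14.6, 6.9; 30.0: 69.6, 15.3, 6.6
- oak (time / h: L / %, G / %, Q / %): 2.50: 43.1, 4.6, 36.6; 5.00: 51.9, 8.8, 21.4; 8.00: 57.9, 12.9, 15.1; 15.0: 60.8, 17.4, 10.7; 30.0: 63.7, 19.8, 7.8
- elm (time / h: L / %, G / %, Q / %): 2.50: 68.4, 5.4, 19.8; 8.00: 75.6, 8.6, 8.8; 15.0: 74.8, 9.5, 8.1; 20.0: 76.0, 10.7, 5.8; 30.0: 76.2, 9.0, 6.7

(scatter of a reading: 0.5 percentage points)

- the stated concentrations are those of everything mixed, before any reaction; amounts are the same in each set-up
- reactions considered so far: 2 J -> Z; J + D -> G; Q + J -> L; Q <-> D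
- the feed brings no volume worth counting
- the earlier runs were made in a closed, stirred flask

- the set-up with the highest share of L in all that became L or G, at the outlet or at the end ("none" if the first two lie within 2 percentage points) (amber / red / violet / teal / none)
- share of L in all that became L or G, at the outlet or at the end, amber
- share of L in all that became L or G, at the outlet or at the end, red
- share of L in all that became L or G, at the outlet or at the end, violet
- share of L in all that became L or G, at the outlet or at the end, teal

1. The bench rule, read from larch, oak and elm at the same equivalents of J, says that the more concentrated of these flasks ends with the cleaner product. To put a number on it, treat G as a small correction to L: take the end ratio of G to L as a length on the c_J axis divided by the charged c_J. Larch, at 30.0 h, gives as a reading the leak concentration 0.104 M, so you expect the share of L in L plus G, the selectivity, to be s = 1/(1 + leak/c_J).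

2. On the elm run the rule gives 90.1% against a reading of 89.4%. On the oak run it gives 69.0% against 76.3%, so it already runs low there.

3. The border comes from the late oak increments, between 8.00 h and 30.0 h, which read a share of 45.7%, and as my own estimate I take that reading as a floor for a flask short of J. The rule falls to that floor at c_J = 0.0874 M, and below this you should stop using it.

4. In amber, the J arrived by 6.00 h is a quarter of the charge, 0.118 M, which is more than the border with none of it counted as used, so I put amber closer to the floor than to the larch share. Teal has its J charged at the start, so the rule gives it the larch share, which I hold as an upper guess, and violet repeats larch.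

5. The forecast: violet best, with amber 52%, red 64%, violet 82% and teal 72%. For teal it reasons, “Q is kept low, so it leaks to D, which J then captures as G”.

6. The flask gives violet best, with amber 54.6%, red 66.3%, violet 83.2% and teal 78.4%. The forecast parts from this at teal, by 6.4 percentage points.

    2 J → Z (k = 8.90 × 10⁻⁵ M⁻¹ s⁻¹)
    J + D → G (k = 4.50 × 10⁻⁴ M⁻¹ s⁻¹)
    Q + J → L (k = 5.10 × 10⁻⁴ M⁻¹ s⁻¹)
    Q ⇌ D (K = 1.20, k = 4.20 × 10⁻⁵ s⁻¹)

On violet the leak concentration simply returns the larch share, 82.0%, so the 83.2% of violet is no test of it. Now take the neighbour of violet charged with 2.80 equiv of J, all else held, where c_J is 1.20 M. The same reckoning gives 92.1%, and that flask gives 90.3%, with 90.3% of L and 9.64% of G at its end.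

(All runs stem from a simulated flask with constants of no real substance.)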